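**Plan**
- Retrosynthesis: the side chain (numbered from the ester carbon) is cut at the Z‑alkene C2=C3 (Still–Gennari olefination) and at C4–C5 (alkylation of an allylic bromide made from a prenyl terminus). The pyran ring is opened at O1–C8a. The benzene ring is taken apart completely, at C8a–C8, C7–C6, C8a–C4a and C5–C6.
- Enabling feature: the benzene ring of the chroman (C4a, C5 with its methyl, C6, C7 with its hydroxyl, C8, C8a with the ring oxygen) is a 4‑alkylated orcinol with two unlike oxygens. It is therefore assembled from an open‑chain diazo enone (supplying C8a, C6, C5, C4a) and a siloxyalkyne (supplying C8, C7), not by substitution of orcinol.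
- Forward order: (R)‑linalool is extended at its vinyl group to the diazo enone; the benzannulation builds the benzene ring first; the free C8a hydroxyl is then made a leaving group and displaced by the tertiary oxygen to close the pyran ring; the side chain is finished last.
- Stereochemistry: C2 (R) is the carbinol carbon of (R)‑linalool, and no bond to it is ever broken. The 6E alkene comes from the E‑selective SeO2 oxidation of the prenyl group, the 2Z alkene from the Still–Gennari reaction.

Key step: step 6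

Remark: commercial (R)‑(−)‑linalool is taken as enantiomerically enriched material whose purity carries unchanged to C2; anions formed by plain deprotonation of a numbered compound (lithium acetylide, enolate, phosphonate carbanion) are regarded as that compound and are not numbered separately.

**Route**

Step 1
Reactants: 1 (R)‑linalool
Product: 2 triethyl{[(3R)‑3,7‑dimethylocta‑1,6‑dien‑3‑yl]oxy}silane
Conditions: Et3SiOTf, 2,6‑lutidine, CH2Cl2, −78 to 0 °C
Reagents that add atoms: triethylsilyl trifluoromethanesulfonate, CC[Si](CC)(CC)OS(=O)(=O)C(F)(F)F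
Why: Silyl triflate silylation of a hindered tertiary alcohol should proceed cleanly with a pyridine base, and the silyl ether prevents lactol formation in the hydroformylation and oxa‑Michael closure onto the later enone while leaving the stereocentre untouched.

Step 2
Reactants: 2 triethyl{[(3R)‑3,7‑dimethylocta‑1,6‑dien‑3‑yl]oxy}silane
Product: 3 (4R)‑4,8‑dimethyl‑4‑(triethylsilyloxy)non‑7‑enal
Conditions: Rh(acac)(CO)2 (1 mol %), Xantphos, CO/H2 (1:1, 10 bar), toluene, 70 °C
Reagents that add atoms: carbon monoxide, [C-]#[O+]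
Why: Rhodium‑catalysed hydroformylation with a wide‑bite‑angle diphosphine should place the formyl group on the terminal vinyl carbon, because the neighbouring quaternary carbon blocks the branched mode and the trisubstituted alkene is inert under these mild conditions.

Step 3
Reactants: 3 (4R)‑4,8‑dimethyl‑4‑(triethylsilyloxy)non‑7‑enal; 4 3‑(triphenylphosphoranylidene)butan‑2‑one
Product: 5 (3E,7R)‑3,7,11‑trimethyl‑7‑(triethylsilyloxy)dodeca‑3,10‑dien‑2‑one
Conditions: 4 (1.5 equiv), toluene, 100 °C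
Reagents that add atoms: none
Why: Wittig olefination of an unhindered aldehyde with a stabilised α‑branched keto ylide should give the E‑trisubstituted enone under the usual thermodynamic control of stabilised ylides.

Step 4
Reactants: 5 (3E,7R)‑3,7,11‑trimethyl‑7‑(triethylsilyloxy)dodeca‑3,10‑dien‑2‑one
Product: 7 (3E,7R)‑1‑diazo‑3,7,11‑trimethyl‑7‑(triethylsilyloxy)dodeca‑3,10‑dien‑2‑one, via trifluoroacetyl diketone 6 (not isolated)
Conditions: LiN(SiMe3)2, THF, −78 °C; CF3CO2CH2CF3, −78 °C; aq. HCl work‑up; then 4‑acetamidobenzenesulfonyl azide, Et3N, H2O, MeCN, rt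
Reagents that add atoms: 4‑acetamidobenzenesulfonyl azide, CC(=O)Nc1ccc(cc1)S(=O)(=O)N=[N+]=[N-]; 2,2,2‑trifluoroethyl trifluoroacetate, O=C(OCC(F)(F)F)C(F)(F)F (trifluoroacetyl group of intermediate 6 only)
Why: Detrifluoroacetylative diazo transfer: the kinetic cross‑conjugated methyl enolate is trifluoroacetylated, and the activated 1,3‑diketone takes up the diazo group from the sulfonyl azide with loss of the trifluoroacetyl group, a sequence developed for α,β‑unsaturated methyl ketones.

Step 5
Reactants: 8 acetylene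
Product: 10 (triisopropylsilyloxy)ethyne, via lithium ethynolate 9 (not isolated)
Conditions: 8 (excess), n‑BuLi, THF, −78 °C; added to t‑BuOOLi [from t‑BuOOH and LiN(SiMe3)2, THF, −78 °C]; −78 to −20 °C; then i‑Pr3SiOTf, −78 to 0 °C; pentane work‑up, short‑path distillation
Reagents that add atoms: tert‑butyl hydroperoxide, CC(C)(C)OO; triisopropylsilyl trifluoromethanesulfonate, CC(C)[Si](OS(=O)(=O)C(F)(F)F)(C(C)C)C(C)C; n‑butyllithium, [Li]CCCC (lithium of intermediate 9 only)
Why: Oxidation of an alkynyllithium by lithium tert‑butylperoxide is the standard entry to lithium ynolates, and the bulky, hard silyl triflate should silylate the ynolate at oxygen to give the siloxyalkyne.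

Step 6
Reactants: 7 (3E,7R)‑1‑diazo‑3,7,11‑trimethyl‑7‑(triethylsilyloxy)dodeca‑3,10‑dien‑2‑one; 10 (triisopropylsilyloxy)ethyne
Product: 15 2‑[(3R)‑3,7‑dimethyl‑3‑(triethylsilyloxy)oct‑6‑en‑1‑yl]‑3‑methyl‑5‑(triisopropylsilyloxy)phenol, via vinylketene 11 (not isolated), via vinylcyclobutenone 12 (not isolated), via dienylketene 13 (not isolated), via cyclohexadienone 14 (not isolated)
Conditions: 10 (2.5 equiv), hν (254 nm, Vycor), degassed ClCH2CH2Cl, rt; then 80 °C
Reagents that add atoms: none
Why: Irradiation expels N2 and the Wolff shift moves the alkenyl carbon C5 from the carbonyl carbon to the former diazo carbon (creating C5–C6), giving vinylketene 11, whose C=C bond adds to the electron‑rich alkyne in a regioselective [2+2] cycloaddition (C8a–C8 and C7–C6) to vinylcyclobutenone 12. Reversible four‑electron electrocyclic opening of 12 (light or 80 °C) breaks C8a–C6 to give dienylketene 13, and the only ring closed, the benzene ring, forms by thermal six‑electron disrotatory electrocyclisation of 13 at C8a–C4a, after which cyclohexadienone 14 enolises to the phenol. The closest known reaction is the Danheiser benzannulation in its photochemical Wolff variant with (triisopropylsilyloxy)alkynes, here run with the parent terminal member. No stereocentre is created in 15, since the sp3 ring carbons of 12 and 14 vanish on aromatisation and the remote silylated carbinol centre is not touched. The selectivity needed is the orientation of the [2+2] step, and the polarised alkyne secures it: its nucleophilic CH terminus bonds to the ketene carbonyl carbon, which puts the free hydroxyl at C8a beside the chain and the silyloxy group at C7. E/Z scrambling of the enone under light is harmless because both geometries end in the same arene, and the excess of 10 should keep the phenol from being acylated by the ketene.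

Step 7
Reactants: 15 2‑[(3R)‑3,7‑dimethyl‑3‑(triethylsilyloxy)oct‑6‑en‑1‑yl]‑3‑methyl‑5‑(triisopropylsilyloxy)phenol
Product: 16 2‑[(3R)‑3,7‑dimethyl‑3‑(triethylsilyloxy)oct‑6‑en‑1‑yl]‑3‑methyl‑5‑(triisopropylsilyloxy)phenyl trifluoromethanesulfonate
Conditions: PhNTf2, Et3N, DMAP (cat.), CH2Cl2, rt
Reagents that add atoms: N‑phenylbis(trifluoromethanesulfonimide), O=S(=O)(N(c1ccccc1)S(=O)(=O)C(F)(F)F)C(F)(F)F
Why: Phenol triflation with the mild N‑phenyltriflimide reagent should be selective for the only free hydroxyl, generates no fluoride and leaves both silyl ethers intact.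

Step 8
Reactants: 16 aryl triflate from step 7
Product: 17 2‑[(3R)‑3‑hydroxy‑3,7‑dimethyloct‑6‑en‑1‑yl]‑3‑methyl‑5‑(triisopropylsilyloxy)phenyl trifluoromethanesulfonate
Conditions: PPTS (0.2 equiv), MeOH/CH2Cl2 (1:1), rt to 40 °C
Reagents that add atoms: none
Why: Acid‑catalysed methanolysis should remove the alkyl triethylsilyl ether, whereas the aryl triisopropylsilyl ether and the aryl triflate are stable to mild acid and the trisubstituted alkene is not protonated.

Step 9
Reactants: 17 hydroxy triflate from step 8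
Product: 18 triisopropyl{[(2R)‑2,5‑dimethyl‑2‑(4‑methylpent‑3‑en‑1‑yl)‑3,4‑dihydro‑2H‑chromen‑7‑yl]oxy}silane
Conditions: Pd(OAc)2 (5 mol %), t‑BuXPhos (2‑di‑tert‑butylphosphino‑2′,4′,6′‑triisopropylbiphenyl, 7.5 mol %), K3PO4, toluene, 90 °C
Reagents that add atoms: none
Why: Proposed new method: oxidative addition of the electron‑rich aryl triflate to zerovalent palladium bearing the bulky biaryl phosphine should give a cationic arylpalladium species that binds the tethered tertiary hydroxyl, K3PO4 deprotonates it, and C–O reductive elimination (the alkoxide carbon has no β‑hydrogen) closes the six‑membered pyran ring at C8a–O1 with the C2 configuration retained because no bond to C2 is touched; the closest known reaction types are the intramolecular Buchwald–Hartwig etherification of aryl bromides by tertiary alcohols and the palladium‑catalysed aryl ether synthesis from aryl triflates and phenols.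

Step 10
Reactants: 18 silyl‑protected chroman from step 9
Product: 20 (2E)‑5‑[(2R)‑2,5‑dimethyl‑7‑(triisopropylsilyloxy)‑3,4‑dihydro‑2H‑chromen‑2‑yl]‑2‑methylpent‑2‑en‑1‑ol, via enal 19 (not isolated)
Conditions: SeO2 (0.3 equiv), t‑BuOOH, salicylic acid (cat.), CH2Cl2, 0 °C to rt; then NaBH4, MeOH, 0 °C
Reagents that add atoms: tert‑butyl hydroperoxide, CC(C)(C)OO (net oxygen source); selenium dioxide, O=[Se]=O (oxygen relay)
Why: Catalytic SeO2/t‑BuOOH allylic oxidation (ene reaction, then [2,3]‑sigmatropic shift) should hydroxylate the E‑methyl group of the only alkene, and the borohydride treatment returns the portion over‑oxidised to enal 19 to the alcohol.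

Step 11
Reactants: 20 allylic alcohol from step 10
Product: 21 {[(2R)‑2‑[(3E)‑5‑bromo‑4‑methylpent‑3‑en‑1‑yl]‑2,5‑dimethyl‑3,4‑dihydro‑2H‑chromen‑7‑yl]oxy}triisopropylsilane
Conditions: CBr4, PPh3, 2,6‑lutidine (cat.), CH2Cl2, 0 °C
Reagents that add atoms: carbon tetrabromide, BrC(Br)(Br)Br
Why: The Appel reaction should convert the primary allylic alcohol to the bromide by SN2 displacement of the oxyphosphonium group, without allylic transposition or loss of alkene geometry.

Step 12
Reactants: 21 allylic bromide from step 11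
Product: 22 (4E)‑7‑[(2R)‑2,5‑dimethyl‑7‑(triisopropylsilyloxy)‑3,4‑dihydro‑2H‑chromen‑2‑yl]‑4‑methylhept‑4‑enenitrile
Conditions: MeCN (5 equiv), n‑BuLi (4.5 equiv), THF, −78 °C; then 21, −78 to −40 °C
Reagents that add atoms: acetonitrile, CC#N
Why: SN2 alkylation of lithioacetonitrile by the primary allylic bromide is a standard two‑carbon homologation of terpenoid allylic halides, and the excess of nucleophile should suppress dialkylation.

Step 13
Reactants: 22 nitrile from step 12
Product: 24 (4E)‑7‑[(2R)‑2,5‑dimethyl‑7‑(triisopropylsilyloxy)‑3,4‑dihydro‑2H‑chromen‑2‑yl]‑4‑methylhept‑4‑enal, via aluminium aldimine 23 (not isolated)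
Conditions: i‑Bu2AlH, CH2Cl2, −78 °C; then 1 M aq. tartaric acid, 0 °C to rt
Reagents that add atoms: water, O; diisobutylaluminium hydride, CC(C)C[AlH]CC(C)C (aluminium and isobutyl groups of intermediate 23 only)
Why: Partial reduction of a nitrile by i‑Bu2AlH stops at the N‑aluminio aldimine 23, which hydrolyses to the aldehyde on acidic work‑up without affecting the aryl silyl ether or the alkene.

Step 14
Reactants: 24 aldehyde from step 13; 25 methyl 2‑[bis(2,2,2‑trifluoroethoxy)phosphoryl]propanoate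
Product: 26 methyl (2Z,6E)‑9‑[(2R)‑2,5‑dimethyl‑7‑(triisopropylsilyloxy)‑3,4‑dihydro‑2H‑chromen‑2‑yl]‑2,6‑dimethylnona‑2,6‑dienoate
Conditions: 25, KN(SiMe3)2, 18‑crown‑6, THF, −78 °C; then 24, −78 °C
Reagents that add atoms: none
Why: In the Still–Gennari olefination the electron‑poor trifluoroethyl phosphonate with a dissociated potassium counter‑ion collapses rapidly and irreversibly from the kinetically favoured adduct, which should give the Z‑trisubstituted enoate.

Step 15
Reactants: 26 silyl‑protected ester from step 14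
Product: 27 methyl (2Z,6E)‑9‑[(2R)‑7‑hydroxy‑2,5‑dimethyl‑3,4‑dihydro‑2H‑chromen‑2‑yl]‑2,6‑dimethylnona‑2,6‑dienoate (CNP0319148.1)
Conditions: n‑Bu4NF, AcOH (1:1), THF, 0 °C
Reagents that add atoms: none
Why: Fluoride cleaves the aryl silyl ether rapidly, and buffering with acetic acid should prevent isomerisation of the Z‑enoate or ester cleavage by the basic phenoxide.

**Compound list**
1 | (R)‑linalool | C=C[C@](C)(O)CCC=C(C)C | starting material
2 | triethyl{[(3R)‑3,7‑dimethylocta‑1,6‑dien‑3‑yl]oxy}silane | C=C[C@](C)(O[Si](CC)(CC)CC)CCC=C(C)C | intermediate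
3 | (4R)‑4,8‑dimethyl‑4‑(triethylsilyloxy)non‑7‑enal | O=CCC[C@](C)(O[Si](CC)(CC)CC)CCC=C(C)C | intermediate
4 | 3‑(triphenylphosphoranylidene)butan‑2‑one | CC(=O)C(C)=P(c1ccccc1)(c1ccccc1)c1ccccc1 | starting material
5 | (3E,7R)‑3,7,11‑trimethyl‑7‑(triethylsilyloxy)dodeca‑3,10‑dien‑2‑one | CC(=O)/C(C)=C/CC[C@](C)(O[Si](CC)(CC)CC)CCC=C(C)C | intermediate
6 | (5E,9R)‑1,1,1‑trifluoro‑5,9,13‑trimethyl‑9‑(triethylsilyloxy)tetradeca‑5,12‑diene‑2,4‑dione | O=C(CC(=O)/C(C)=C/CC[C@](C)(O[Si](CC)(CC)CC)CCC=C(C)C)C(F)(F)F | intermediate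
7 | (3E,7R)‑1‑diazo‑3,7,11‑trimethyl‑7‑(triethylsilyloxy)dodeca‑3,10‑dien‑2‑one | [N-]=[N+]=CC(=O)/C(C)=C/CC[C@](C)(O[Si](CC)(CC)CC)CCC=C(C)C | intermediate
8 | acetylene | C#C | starting material
9 | lithium ethynolate | [Li+].[O-]C#C | intermediate
10 | (triisopropylsilyloxy)ethyne | C#CO[Si](C(C)C)(C(C)C)C(C)C | intermediate
11 | (3E,7R)‑3,7,11‑trimethyl‑7‑(triethylsilyloxy)dodeca‑1,3,10‑trien‑1‑one (vinylketene) | O=C=C/C(C)=C/CC[C@](C)(O[Si](CC)(CC)CC)CCC=C(C)C | intermediate
12 | 4‑[(2E,6R)‑6,10‑dimethyl‑6‑(triethylsilyloxy)undeca‑2,9‑dien‑2‑yl]‑3‑(triisopropylsilyloxy)cyclobut‑2‑en‑1‑one (both C4 epimers) | O=C1C=C(O[Si](C(C)C)(C(C)C)C(C)C)C1/C(C)=C/CC[C@](C)(O[Si](CC)(CC)CC)CCC=C(C)C | intermediate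
13 | (3E,5E,9R)‑5,9,13‑trimethyl‑9‑(triethylsilyloxy)‑3‑(triisopropylsilyloxy)tetradeca‑1,3,5,12‑tetraen‑1‑one (dienylketene) | O=C=C/C(O[Si](C(C)C)(C(C)C)C(C)C)=C\C(C)=C\CC[C@](C)(O[Si](CC)(CC)CC)CCC=C(C)C | intermediate
14 | 6‑[(3R)‑3,7‑dimethyl‑3‑(triethylsilyloxy)oct‑6‑en‑1‑yl]‑5‑methyl‑3‑(triisopropylsilyloxy)cyclohexa‑2,4‑dien‑1‑one (both C6 epimers) | O=C1C=C(O[Si](C(C)C)(C(C)C)C(C)C)C=C(C)C1CC[C@](C)(O[Si](CC)(CC)CC)CCC=C(C)C | intermediate
15 | 2‑[(3R)‑3,7‑dimethyl‑3‑(triethylsilyloxy)oct‑6‑en‑1‑yl]‑3‑methyl‑5‑(triisopropylsilyloxy)phenol | Oc1cc(O[Si](C(C)C)(C(C)C)C(C)C)cc(C)c1CC[C@](C)(O[Si](CC)(CC)CC)CCC=C(C)C | intermediate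
16 | 2‑[(3R)‑3,7‑dimethyl‑3‑(triethylsilyloxy)oct‑6‑en‑1‑yl]‑3‑methyl‑5‑(triisopropylsilyloxy)phenyl trifluoromethanesulfonate | O=S(=O)(Oc1cc(O[Si](C(C)C)(C(C)C)C(C)C)cc(C)c1CC[C@](C)(O[Si](CC)(CC)CC)CCC=C(C)C)C(F)(F)F | intermediate
17 | 2‑[(3R)‑3‑hydroxy‑3,7‑dimethyloct‑6‑en‑1‑yl]‑3‑methyl‑5‑(triisopropylsilyloxy)phenyl trifluoromethanesulfonate | O=S(=O)(Oc1cc(O[Si](C(C)C)(C(C)C)C(C)C)cc(C)c1CC[C@](C)(O)CCC=C(C)C)C(F)(F)F | intermediate
18 | triisopropyl{[(2R)‑2,5‑dimethyl‑2‑(4‑methylpent‑3‑en‑1‑yl)‑3,4‑dihydro‑2H‑chromen‑7‑yl]oxy}silane | CC(C)=CCC[C@]1(C)CCc2c(C)cc(O[Si](C(C)C)(C(C)C)C(C)C)cc2O1 | intermediate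
19 | (2E)‑5‑[(2R)‑2,5‑dimethyl‑7‑(triisopropylsilyloxy)‑3,4‑dihydro‑2H‑chromen‑2‑yl]‑2‑methylpent‑2‑enal | O=C/C(C)=C/CC[C@]1(C)CCc2c(C)cc(O[Si](C(C)C)(C(C)C)C(C)C)cc2O1 | intermediate
20 | (2E)‑5‑[(2R)‑2,5‑dimethyl‑7‑(triisopropylsilyloxy)‑3,4‑dihydro‑2H‑chromen‑2‑yl]‑2‑methylpent‑2‑en‑1‑ol | OC/C(C)=C/CC[C@]1(C)CCc2c(C)cc(O[Si](C(C)C)(C(C)C)C(C)C)cc2O1 | intermediate
21 | {[(2R)‑2‑[(3E)‑5‑bromo‑4‑methylpent‑3‑en‑1‑yl]‑2,5‑dimethyl‑3,4‑dihydro‑2H‑chromen‑7‑yl]oxy}triisopropylsilane | BrC/C(C)=C/CC[C@]1(C)CCc2c(C)cc(O[Si](C(C)C)(C(C)C)C(C)C)cc2O1 | intermediate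
22 | (4E)‑7‑[(2R)‑2,5‑dimethyl‑7‑(triisopropylsilyloxy)‑3,4‑dihydro‑2H‑chromen‑2‑yl]‑4‑methylhept‑4‑enenitrile | N#CCC/C(C)=C/CC[C@]1(C)CCc2c(C)cc(O[Si](C(C)C)(C(C)C)C(C)C)cc2O1 | intermediate
23 | N‑(diisobutylalumanyl) aldimine of 24 | CC(C)C[Al](CC(C)C)N=CCC/C(C)=C/CC[C@]1(C)CCc2c(C)cc(O[Si](C(C)C)(C(C)C)C(C)C)cc2O1 | intermediate
24 | (4E)‑7‑[(2R)‑2,5‑dimethyl‑7‑(triisopropylsilyloxy)‑3,4‑dihydro‑2H‑chromen‑2‑yl]‑4‑methylhept‑4‑enal | O=CCC/C(C)=C/CC[C@]1(C)CCc2c(C)cc(O[Si](C(C)C)(C(C)C)C(C)C)cc2O1 | intermediate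
25 | methyl 2‑[bis(2,2,2‑trifluoroethoxy)phosphoryl]propanoate | COC(=O)C(C)P(=O)(OCC(F)(F)F)OCC(F)(F)F | starting material
26 | methyl (2Z,6E)‑9‑[(2R)‑2,5‑dimethyl‑7‑(triisopropylsilyloxy)‑3,4‑dihydro‑2H‑chromen‑2‑yl]‑2,6‑dimethylnona‑2,6‑dienoate | COC(=O)/C(C)=C\CC/C(C)=C/CC[C@]1(C)CCc2c(C)cc(O[Si](C(C)C)(C(C)C)C(C)C)cc2O1 | intermediate
27 | methyl (2Z,6E)‑9‑[(2R)‑7‑hydroxy‑2,5‑dimethyl‑3,4‑dihydro‑2H‑chromen‑2‑yl]‑2,6‑dimethylnona‑2,6‑dienoate | COC(=O)/C(C)=C\CC/C(C)=C/CC[C@]1(C)CCc2c(C)cc(O)cc2O1 | target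

**Step count**
Total: 15 steps. Longest linear sequence: 14 steps (steps 1–4 and 6–15 from (R)‑linalool); step 5 is a one‑step side branch.

**Steps most likely to fail**

1. Step 9 (proposed new method). The risk is that C–O reductive elimination from the arylpalladium alkoxide is slower than S–O cleavage of the triflate back to the phenol or than hydrodetriflation, so that the ring does not close. The fallback uses only known chemistry and sets out from triflate 16. The triflate is exchanged for bromide by the known palladium‑catalysed conversion of aryl triflates into aryl bromides (Pd2(dba)3, t‑BuBrettPhos, KBr, phase‑transfer additive, toluene, 100 °C), which should give [3‑bromo‑4‑[(3R)‑3,7‑dimethyl‑3‑(triethylsilyloxy)oct‑6‑en‑1‑yl]‑5‑methylphenoxy]triisopropylsilane F1. Methanolysis with PPTS as in step 8 should then give (3R)‑1‑[2‑bromo‑6‑methyl‑4‑(triisopropylsilyloxy)phenyl]‑3,7‑dimethyloct‑6‑en‑3‑ol F2. This is closed under the established conditions for tertiary alcohols and aryl bromides (Pd(OAc)2, Tol‑BINAP, K2CO3, toluene, 100 °C), returning to the route at chroman 18.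

2. Step 6 (key step). The risk is that capture of the photogenerated vinylketene by the alkyne loses out to ketene dimerisation or to acylation of the product phenol, and that the siloxyalkyne or the phenol degrades under short‑wavelength light. The fallback keeps the same two fragments but reverses their roles and sets out from diazo enone 7. C‑silylation with triisopropylsilyl triflate and i‑Pr2NEt should give (3E,7R)‑1‑diazo‑3,7,11‑trimethyl‑7‑(triethylsilyloxy)‑1‑(triisopropylsilyl)dodeca‑3,10‑dien‑2‑one F3. Its photochemical Wolff rearrangement, run without any partner, should give the isolable (3E,7R)‑3,7,11‑trimethyl‑7‑(triethylsilyloxy)‑2‑(triisopropylsilyl)dodeca‑1,3,10‑trien‑1‑one F4. Addition of lithium ethynolate 9 (released from 10 with MeLi in THF) at the ketene carbonyl carbon forms C8–C7, six‑electron electrocyclisation closes C8a–C4a, and a 1,3 carbon‑to‑oxygen silyl shift moves the silyl group onto the C7 oxygen. Protonation then returns to the route at phenol 15. This silylvinylketene–ynolate benzannulation is known for substituted ynolates.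

3. Step 5. The risk is that monolithium acetylide disproportionates on warming before oxygen transfer, so that little ynolate is formed, and that the peroxide by‑products complicate isolation of the volatile product. The fallback generates the ynolate by ring fragmentation instead and sets out from commercially available 3‑phenylisoxazole F5. Deprotonation at C5 with LiN(i‑Pr)2 in THF at −78 °C triggers the classical base cleavage of 5‑unsubstituted isoxazoles to benzonitrile and lithium ethynolate 9. Silylation with triisopropylsilyl triflate and filtration through a short pad with pentane to remove benzonitrile returns to the route at 10.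

**Further compounds**
F1 | step 9 | [3‑bromo‑4‑[(3R)‑3,7‑dimethyl‑3‑(triethylsilyloxy)oct‑6‑en‑1‑yl]‑5‑methylphenoxy]triisopropylsilane | Brc1cc(O[Si](C(C)C)(C(C)C)C(C)C)cc(C)c1CC[C@](C)(O[Si](CC)(CC)CC)CCC=C(C)C
F2 | step 9 | (3R)‑1‑[2‑bromo‑6‑methyl‑4‑(triisopropylsilyloxy)phenyl]‑3,7‑dimethyloct‑6‑en‑3‑ol | Brc1cc(O[Si](C(C)C)(C(C)C)C(C)C)cc(C)c1CC[C@](C)(O)CCC=C(C)C
F3 | step 6 | (3E,7R)‑1‑diazo‑3,7,11‑trimethyl‑7‑(triethylsilyloxy)‑1‑(triisopropylsilyl)dodeca‑3,10‑dien‑2‑one | [N-]=[N+]=C([Si](C(C)C)(C(C)C)C(C)C)C(=O)/C(C)=C/CC[C@](C)(O[Si](CC)(CC)CC)CCC=C(C)C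
F4 | step 6 | (3E,7R)‑3,7,11‑trimethyl‑7‑(triethylsilyloxy)‑2‑(triisopropylsilyl)dodeca‑1,3,10‑trien‑1‑one | O=C=C([Si](C(C)C)(C(C)C)C(C)C)/C(C)=C/CC[C@](C)(O[Si](CC)(CC)CC)CCC=C(C)C
F5 | step 5 | 3‑phenylisoxazole | c1ccc(cc1)-c1ccon1
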